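## Plan

- Numbering used throughout (tetrahydrobenzofuranone): O1, C2, C3, C3a, C4(=O), C5, C6, C7, C7a. The retrosynthesis first removes the C5 hydroxyl (enolate hydroxylation) and takes the acid carbon back to a methyl group. It then cuts three bonds that are made in one operation: C5–C6 and C3a–C7a of the carbocycle (methyl ketone + acrylate, a (3+3) Michael–Claisen annulation) and O1–C2 (epoxide opening). The C3–C3a bond goes back to an epoxy iodide and acetone.
- Enabling feature: the six-membered ring is a cyclohexane-1,3-dione in disguise. C4=O and the enol-ether carbon C7a flank C3a, C5 is alpha to C4 and C6 is beta to C7a, so C3a–C4–C5 is a ketone and C6–C7–C7a an acrylate. While C5 is still CH2 the dione is symmetric, so either enol oxygen closes the same dihydrofuran.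
- Forward order: the chain comes first ((2Z,6E)-farnesol supplies all fifteen chain carbons), then Sharpless epoxidation and attachment of the acetone unit. The carbocycle and then the dihydrofuran form in one pot, followed by oxidation at the chain terminus, at C5 and to the acid.
- Stereochemistry: one catalytic epoxidation of the (Z)-allylic alcohol sets both epoxide centres. The carbinol centre (S) is carried through; C2 (S) arises by stereospecific inversion of the (R) epoxide carbon in the key step (Z-epoxide plus anti opening gives the required S,S pair). C5 (R) is set by a reagent-controlled enolate hydroxylation.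

Key step: step 4

Assumption 1: (2Z,6E)-farnesol is bought isomerically pure (catalogue compound, CAS 3790-71-4).
Assumption 2: the (+)-(2R,8aS) oxaziridine is taken to attack the Re face at C5 of the sodium enolate; if the sense proves opposite, its commercial antipode is used in the same way.

## Route

Step 1
Reactants: 1 (2Z,6E)-farnesol
Product: 2 [(2R,3S)-3-[(3E)-4,8-dimethylnona-3,7-dien-1-yl]-3-methyloxiran-2-yl]methanol
Conditions: Ti(OiPr)4 (10 mol %), D-(−)-diethyl tartrate (12 mol %), t-BuOOH, 4 Å MS, CH2Cl2, −20 °C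
Reagents that add atoms: tert-butyl hydroperoxide CC(C)(C)OO
Why: Sharpless asymmetric epoxidation is directed by the allylic hydroxyl and so touches only the 2,3-alkene; with D-(−)-tartrate the (Z)-trisubstituted allylic alcohol should give the (2R,3S) epoxide, which fixes the later carbinol centre and pre-sets C2 for inversion.

Step 2
Reactants: 2 [(2R,3S)-3-[(3E)-4,8-dimethylnona-3,7-dien-1-yl]-3-methyloxiran-2-yl]methanol
Product: 3 (2S,3S)-3-[(3E)-4,8-dimethylnona-3,7-dien-1-yl]-2-(iodomethyl)-3-methyloxirane
Conditions: I2, PPh3, imidazole, THF, 0 °C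
Reagents that add atoms: iodine II
Why: Garegg–Samuelsson (Appel-type) iodination replaces the primary hydroxyl by SN2 at CH2 under buffered conditions, so neither epoxide centre is touched (the 2S label of the iodide is a priority change only).

Step 3
Reactants: 3 (2S,3S)-3-[(3E)-4,8-dimethylnona-3,7-dien-1-yl]-2-(iodomethyl)-3-methyloxirane; 4 acetone N,N-dimethylhydrazone
Product: 6 4-[(2R,3S)-3-[(3E)-4,8-dimethylnona-3,7-dien-1-yl]-3-methyloxiran-2-yl]butan-2-one, via alkylated dimethylhydrazone 5 (not isolated)
Conditions: 4, LiN(iPr)2, THF, 0 °C; 3, −78 → 0 °C; then Cu(OAc)2, THF/H2O, rt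
Reagents that add atoms: water O
Why: Aza-enolate (hydrazone) alkylation: the lithiated dimethylhydrazone of acetone displaces the primary iodide by SN2 and the hydrazone is then hydrolysed near neutral pH with Cu(OAc)2, which the trisubstituted epoxide should survive; no stereocentre is formed.

Step 4
Reactants: 6 4-[(2R,3S)-3-[(3E)-4,8-dimethylnona-3,7-dien-1-yl]-3-methyloxiran-2-yl]butan-2-one; 7 methyl acrylate
Product: 10 (2S)-2-[(2S,5E)-2-hydroxy-6,10-dimethylundeca-5,9-dien-2-yl]-3,5,6,7-tetrahydro-1-benzofuran-4(2H)-one, via keto ester 8 (not isolated), via epoxy dione 9 (not isolated)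
Conditions: LiN(iPr)2 (1.05 equiv), THF, −78 °C; 7 (1.0 equiv, slow addition), −78 → 0 °C; then MeOH, 50 °C; AcOH
Reagents that add atoms: none
Why: Kinetic deprotonation at CH3 gives the terminal lithium enolate, which adds 1,4 to methyl acrylate (C5–C6); the ester enolate then passes its charge by a six-centre proton transfer to the internal alpha carbon C3a, which acylates on the ester with loss of methoxide (C3a–C7a), the known Michael–Claisen (3+3) annulation of ketone enolates with acrylates to cyclohexane-1,3-diones. The carbocycle thus closes by a 6-exo-trig Dieckmann-type acylation, and the dione enolate then closes the dihydrofuran by 5-exo-tet attack of an enol oxygen on the secondary epoxide carbon, the known base-mediated cyclisation of 2-(2,3-epoxyalkyl)-1,3-diones. The only stereocentre made, C2, arises by SN2 inversion of the (R) epoxide carbon, and the carbinol centre is carried through because its C–O bond is never broken. The regiochemistry (Michael at CH3, Claisen at CH2) is secured by the kinetic base and by ring size, since only the C3a enolate reaches the ester through a six-membered transition state while a C5 enolate would have to form a four-membered ring. The two dione oxygens need no differentiation because the 2-substituted dione is symmetric at this stage (C5 and C7 are both CH2), and under basic, non-ionising conditions 5-exo attack at the less substituted carbon should win over 6-endo attack at the tertiary one and over C-alkylation. Attack of the simple ketone enolates on the hindered trisubstituted epoxide should be slow between −78 and 0 °C compared with conjugate addition and Dieckmann closure, so the epoxide is expected to last until the dione enolate exists.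

Step 5
Reactants: 10 (2S)-2-[(2S,5E)-2-hydroxy-6,10-dimethylundeca-5,9-dien-2-yl]-3,5,6,7-tetrahydro-1-benzofuran-4(2H)-one
Product: 11 (2S)-2-[(2S,5E,9E)-2,11-dihydroxy-6,10-dimethylundeca-5,9-dien-2-yl]-3,5,6,7-tetrahydro-1-benzofuran-4(2H)-one
Conditions: SeO2 (cat.), t-BuOOH, CH2Cl2, 0 °C → rt
Reagents that add atoms: tert-butyl hydroperoxide CC(C)(C)OO
Why: Catalytic SeO2/t-BuOOH allylic oxidation (ene reaction, then [2,3]-sigmatropic shift, with the hydroperoxide as the stoichiometric oxygen source) is known on polyprenyl chains to pick the (E)-methyl of the terminal isopropylidene group, which should give the (9E)-allylic alcohol and leave the more hindered internal alkene and the vinylogous ester alone.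

Step 6
Reactants: 11 (2S)-2-[(2S,5E,9E)-2,11-dihydroxy-6,10-dimethylundeca-5,9-dien-2-yl]-3,5,6,7-tetrahydro-1-benzofuran-4(2H)-one
Product: 12 (2S,5R)-2-[(2S,5E,9E)-2,11-dihydroxy-6,10-dimethylundeca-5,9-dien-2-yl]-5-hydroxy-3,5,6,7-tetrahydro-1-benzofuran-4(2H)-one
Conditions: NaN(SiMe3)2 (3.3 equiv), THF, −78 °C; (+)-(2R,8aS)-(camphorsulfonyl)oxaziridine, −78 °C; AcOH
Reagents that add atoms: (+)-(2R,8aS)-(camphorsulfonyl)oxaziridine O=S1(=O)C[C@@]23CC[C@@H](C2(C)C)C[C@]34ON14
Why: Davis enolate hydroxylation: the excess base first takes the two hydroxyl protons and then forms the kinetic cross-conjugated sodium enolate at C5 (alpha' position of the vinylogous ester), and the enantiopure N-sulfonyloxaziridine transfers oxygen to one face of it, so that the camphor skeleton of the reagent and not the remote C2 centre should set (5R).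

Step 7
Reactants: 12 (2S,5R)-2-[(2S,5E,9E)-2,11-dihydroxy-6,10-dimethylundeca-5,9-dien-2-yl]-5-hydroxy-3,5,6,7-tetrahydro-1-benzofuran-4(2H)-one
Product: 14 (2E,6E,10S)-10-hydroxy-10-[(2S,5R)-5-hydroxy-4-oxo-2,3,4,5,6,7-hexahydro-1-benzofuran-2-yl]-2,6-dimethylundeca-2,6-dienoic acid, via enal 13 (not isolated)
Conditions: TEMPO (2,2,6,6-tetramethylpiperidin-1-oxyl, cat.), PhI(OAc)2, CH2Cl2, rt; then NaClO2, NaH2PO4, 2-methyl-2-butene, t-BuOH/H2O, 0 °C
Reagents that add atoms: sodium chlorite [Na+].[O-]Cl=O
Why: Oxoammonium (TEMPO/PhI(OAc)2) oxidation takes the primary allylic alcohol in preference to the secondary and tertiary hydroxyls, and Pinnick oxidation of the resulting enal, with 2-methyl-2-butene as hypochlorite scavenger, should give the (E)-2-methyl-2-enoic acid without epimerising C5 or touching the alkenes.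

## Compound list

1 | (2Z,6E)-3,7,11-trimethyldodeca-2,6,10-trien-1-ol ((2Z,6E)-farnesol) | CC(C)=CCC/C(C)=C/CC/C(C)=C\CO | starting material
2 | [(2R,3S)-3-[(3E)-4,8-dimethylnona-3,7-dien-1-yl]-3-methyloxiran-2-yl]methanol | CC(C)=CCC/C(C)=C/CC[C@]1(C)O[C@@H]1CO | intermediate
3 | (2S,3S)-3-[(3E)-4,8-dimethylnona-3,7-dien-1-yl]-2-(iodomethyl)-3-methyloxirane | CC(C)=CCC/C(C)=C/CC[C@]1(C)O[C@@H]1CI | intermediate
4 | acetone N,N-dimethylhydrazone | CC(C)=NN(C)C | starting material
5 | (E)-N,N-dimethylhydrazone of 4-[(2R,3S)-3-[(3E)-4,8-dimethylnona-3,7-dien-1-yl]-3-methyloxiran-2-yl]butan-2-one | CC(C)=CCC/C(C)=C/CC[C@]1(C)O[C@@H]1CC/C(C)=N/N(C)C | intermediate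
6 | 4-[(2R,3S)-3-[(3E)-4,8-dimethylnona-3,7-dien-1-yl]-3-methyloxiran-2-yl]butan-2-one | CC(C)=CCC/C(C)=C/CC[C@]1(C)O[C@@H]1CCC(C)=O | intermediate
7 | methyl acrylate | COC(=O)C=C | starting material
8 | methyl 7-[(2R,3S)-3-[(3E)-4,8-dimethylnona-3,7-dien-1-yl]-3-methyloxiran-2-yl]-5-oxoheptanoate | CC(C)=CCC/C(C)=C/CC[C@]1(C)O[C@@H]1CCC(=O)CCCC(=O)OC | intermediate
9 | 2-{[(2R,3S)-3-[(3E)-4,8-dimethylnona-3,7-dien-1-yl]-3-methyloxiran-2-yl]methyl}cyclohexane-1,3-dione | CC(C)=CCC/C(C)=C/CC[C@]1(C)O[C@@H]1CC2C(=O)CCCC2=O | intermediate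
10 | (2S)-2-[(2S,5E)-2-hydroxy-6,10-dimethylundeca-5,9-dien-2-yl]-3,5,6,7-tetrahydro-1-benzofuran-4(2H)-one | C/C(=C\CC[C@](C)(O)[C@@H]1CC2=C(CCCC2=O)O1)CCC=C(C)C | intermediate
11 | (2S)-2-[(2S,5E,9E)-2,11-dihydroxy-6,10-dimethylundeca-5,9-dien-2-yl]-3,5,6,7-tetrahydro-1-benzofuran-4(2H)-one | C/C(=C\CC[C@](C)(O)[C@@H]1CC2=C(CCCC2=O)O1)CC/C=C(\C)CO | intermediate
12 | (2S,5R)-2-[(2S,5E,9E)-2,11-dihydroxy-6,10-dimethylundeca-5,9-dien-2-yl]-5-hydroxy-3,5,6,7-tetrahydro-1-benzofuran-4(2H)-one | C/C(=C\CC[C@](C)(O)[C@@H]1CC2=C(CC[C@@H](O)C2=O)O1)CC/C=C(\C)CO | intermediate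
13 | (2E,6E,10S)-10-hydroxy-10-[(2S,5R)-5-hydroxy-4-oxo-2,3,4,5,6,7-hexahydro-1-benzofuran-2-yl]-2,6-dimethylundeca-2,6-dienal | C/C(=C\CC[C@](C)(O)[C@@H]1CC2=C(CC[C@@H](O)C2=O)O1)CC/C=C(\C)C=O | intermediate
14 | (2E,6E,10S)-10-hydroxy-10-[(2S,5R)-5-hydroxy-4-oxo-2,3,4,5,6,7-hexahydro-1-benzofuran-2-yl]-2,6-dimethylundeca-2,6-dienoic acid | C/C(=C\CC[C@](C)(O)[C@@H]1CC2=C(CC[C@@H](O)C2=O)O1)CC/C=C(\C)C(=O)O | target

## Totals and risks

Total step count: 7. Longest linear sequence: 7 steps (from 1).

Steps most likely to fail: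

Step 4 (key step). The lithium ester enolate formed after the conjugate addition may add to further acrylate (oligomerisation, second Michael addition) instead of relaying its charge, or a ketone enolate may open the epoxide before the dione exists. Fallback: setting out from 2, Parikh–Doering oxidation (SO3·pyridine, DMSO, Et3N) would give (2S,3S)-3-[(3E)-4,8-dimethylnona-3,7-dien-1-yl]-3-methyloxirane-2-carbaldehyde F1. Three-component reductive alkylation of purchased cyclohexane-1,3-dione with this aldehyde and the Hantzsch ester diethyl 2,6-dimethyl-1,4-dihydropyridine-3,5-dicarboxylate under L-proline catalysis would proceed by Knoevenagel condensation to the alkylidene dione 2-{[(2R,3S)-3-[(3E)-4,8-dimethylnona-3,7-dien-1-yl]-3-methyloxiran-2-yl]methylidene}cyclohexane-1,3-dione F2, then transfer hydrogenation to epoxy dione 9. K2CO3 in MeOH should close 9 to 10, where the route is rejoined.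

Step 6. Facial selectivity of the oxygen transfer may be poor, because the reagent is the only control element at a centre remote from C2. Fallback: setting out from 10, hydroxylation of its sodium enolate with racemic 3-phenyl-2-(phenylsulfonyl)oxaziridine would give the pair of C5 epimers (2S,5RS)-5-hydroxy-2-[(2S,5E)-2-hydroxy-6,10-dimethylundeca-5,9-dien-2-yl]-3,5,6,7-tetrahydro-1-benzofuran-4(2H)-one F3. Acylation with vinyl acetate catalysed by Burkholderia cepacia lipase should, by the empirical rule for secondary alcohols with the carbonyl side taken as the large substituent, take the (5R) epimer and give (2S,5R)-2-[(2S,5E)-2-hydroxy-6,10-dimethylundeca-5,9-dien-2-yl]-4-oxo-2,3,4,5,6,7-hexahydro-1-benzofuran-5-yl acetate F4, which is separated by chromatography from the unreacted (5S) component of F3. Hydrolysis of F4 by the same lipase in phosphate buffer at pH 7, which avoids base epimerisation of the ketol, should give (2S,5R)-5-hydroxy-2-[(2S,5E)-2-hydroxy-6,10-dimethylundeca-5,9-dien-2-yl]-3,5,6,7-tetrahydro-1-benzofuran-4(2H)-one F5. F5 then takes the SeO2/t-BuOOH oxidation of step 5 and comes back to the route at 12.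

Step 5. Site selectivity between the two trisubstituted alkenes may be incomplete, and the allylic alcohol may be over-oxidised. Fallback: setting out from 10, olefin cross-metathesis with methacrolein, catalysed by RuCl2(H2IMes)(=CH-C6H4-2-OiPr) (second-generation Hoveyda–Grubbs catalyst), should exchange the terminal isopropylidene group for the (E)-2-methylpropenal end and give (2E,6E,10S)-10-hydroxy-2,6-dimethyl-10-[(2S)-4-oxo-2,3,4,5,6,7-hexahydro-1-benzofuran-2-yl]undeca-2,6-dienal F6. The hindered internal alkene should not take part. Luche reduction (NaBH4, CeCl3·7H2O, MeOH, −78 °C) should then reduce the aldehyde alone, the vinylogous ester carbonyl being far less electrophilic, and give 11, where the route is rejoined.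

Further compounds
F1 | step 4 | (2S,3S)-3-[(3E)-4,8-dimethylnona-3,7-dien-1-yl]-3-methyloxirane-2-carbaldehyde | CC(C)=CCC/C(C)=C/CC[C@]1(C)O[C@@H]1C=O
F2 | step 4 | 2-{[(2R,3S)-3-[(3E)-4,8-dimethylnona-3,7-dien-1-yl]-3-methyloxiran-2-yl]methylidene}cyclohexane-1,3-dione | CC(C)=CCC/C(C)=C/CC[C@]1(C)O[C@@H]1C=C2C(=O)CCCC2=O
F3 | step 6 | (2S,5RS)-5-hydroxy-2-[(2S,5E)-2-hydroxy-6,10-dimethylundeca-5,9-dien-2-yl]-3,5,6,7-tetrahydro-1-benzofuran-4(2H)-one (pair of C5 epimers) | C/C(=C\CC[C@](C)(O)[C@@H]1CC2=C(CCC(O)C2=O)O1)CCC=C(C)C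
F4 | step 6 | (2S,5R)-2-[(2S,5E)-2-hydroxy-6,10-dimethylundeca-5,9-dien-2-yl]-4-oxo-2,3,4,5,6,7-hexahydro-1-benzofuran-5-yl acetate | C/C(=C\CC[C@](C)(O)[C@@H]1CC2=C(CC[C@@H](OC(C)=O)C2=O)O1)CCC=C(C)C
F5 | step 6 | (2S,5R)-5-hydroxy-2-[(2S,5E)-2-hydroxy-6,10-dimethylundeca-5,9-dien-2-yl]-3,5,6,7-tetrahydro-1-benzofuran-4(2H)-one | C/C(=C\CC[C@](C)(O)[C@@H]1CC2=C(CC[C@@H](O)C2=O)O1)CCC=C(C)C
F6 | step 5 | (2E,6E,10S)-10-hydroxy-2,6-dimethyl-10-[(2S)-4-oxo-2,3,4,5,6,7-hexahydro-1-benzofuran-2-yl]undeca-2,6-dienal | C/C(=C\CC[C@](C)(O)[C@@H]1CC2=C(CCCC2=O)O1)CC/C=C(\C)C=O
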